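**Bench note.** Product in the gamma run climbed almost straight, to 7% at 20.0 d, a rate of 0.00350 d⁻¹ as a fraction of the charge. The alpha run began at 0.0400 d⁻¹.

| flask | substrate | coupling partner | base | temperature | remark | time |
|---|---|---|---|---|---|---|
| gamma | 5 mM | 0.70 equiv | 0.30 equiv | 75 °C | run made earlier |  |
| alpha | 26 mM | 0.70 equiv | 0.30 equiv | 86 °C | run made earlier |  |
| autumn | 8.0 mM | 0.700 equiv | 0.300 equiv |  | at 70 °C throughout | 30 d |
| summer | 32 mM | 0.700 equiv | 0.300 equiv |  | at 90 °C until 6.0 d, from then on at 70 °C | 20 d |

| run | time / d | product / % |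
|---|---|---|
| gamma | 1.25 | 0 |
| gamma | 4.00 | 2 |
| gamma | 8.00 | 3 |
| gamma | 10.0 | 4 |
| gamma | 15.0 | 5 |
| gamma | 20.0 | 7 |
| alpha | 1.67 | 7 |
| alpha | 3.00 | 12 |
| alpha | 5.00 | 15 |
| alpha | 6.00 | 19 |
| alpha | 8.00 | 27 |
| alpha | 10.0 | 27 |

(readings scatter by 1.5 percentage points)

* which one finishes higher in amount of product, in percent of the substrate charged ("neither" within 2 percentage points) (autumn / summer / neither)
* amount of product at the end, in percent of the substrate charged, autumn
* amount of product at the end, in percent of the substrate charged, summer

**My reckoning.** Alpha gained a factor 11.4 on gamma while its [substrate] stood 5.20 times higher. I let the rate follow [substrate], which left a factor 2.20 for going from 75 °C to 86 °C.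

**Frozen rate.** I defined the frozen rate as the rate of a flask whose [substrate] and [coupling partner] hold at their charge (pseudo-zero-order). For autumn it came to 0.00392 d⁻¹, so I expected 11.7% of product in autumn at its end.

**Summer.** By the same scaling, summer ran 0.0656 d⁻¹ hot and 0.0157 d⁻¹ after cooling. I reckoned that summer would reach alpha's 27% in 4.88 d, before its change at 6.0 d, so I expected it to finish above autumn's 11.7%.

**The forecast.** It said summer, with 13% for autumn and 30% for summer, reading that “the 0.30 equiv base caps the yield at about 30%”, whereas my summer reckoning held no cap.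

**The flask.** Summer finished higher, at 45.0% against 10.1% for autumn.

    substrate + coupling partner + by-product → product + 2 by-product (k = 64.0 M⁻² h⁻¹, Ea = 58.0 kJ mol⁻¹)
    substrate + coupling partner → product + by-product (k = 0.130 M⁻¹ h⁻¹, Ea = 79.0 kJ mol⁻¹)
    base + by-product ⇌ salt, settled at all times (K = 15000 M⁻¹, ΔH = −42.0 kJ mol⁻¹)
    (constants at 90 °C)

**Early autumn.** Autumn's product stood at 5.35% after 15.0 d and 10.1% after 30.0 d, with substrate still at 89.9% of its charge, so my 11.7% lay 1.6 percentage points high. The neighbour is the autumn flask read at 8.0 d, with its amounts and temperature held. The frozen rate gave it 3.14%. That neighbour kept 97% of its substrate and 90% of its base, and held 2.94% of product.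

All runs are simulated with made-up constants, noise included.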